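**Strategy.** Labels: C1 (fusion carbon carrying OAc), C2 (guaiacyl-bearing CH), O3, C4 (OCH2), C5 (fusion CH), C6 (veratryl-bearing CH), O7, C8; ring A = C1–C2–O3–C4–C5, ring B = C5–C6–O7–C8–C1. Taking O3 out of ring A leaves a cyclobutanone (C1, C2, C4, C5; C4=O) cis-fused to ring B, the ketene adduct of the C1=C5 silyl enol ether of ring B. The key step exploits the strained C4 carbonyl flanked by electron-rich benzylic C2: a peracid inserts O3 between C2 and C4 with retention, delivering the ring A lactone with all four stereocentres set. The precursor is the cis-fused, exo-aryl, 1-silyloxy cyclobutanone 14.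

Key step: step 9

Assumption: the (R)-BINAP ruthenium catalyst is taken to give the (S)-carbinol from this β-aryl β-keto ester, as it does with ethyl benzoylacetate; the mirror-image ligand would be used if the sense proved opposite. (C1–C8 in the Why lines are the labels above; systematic names carry their own locants.)

Step 1
Reactants: 1 ethyl 3-(3,4-dimethoxyphenyl)-3-oxopropanoate
Product: 2 ethyl (3S)-3-(3,4-dimethoxyphenyl)-3-hydroxypropanoate
Conditions: H2 (30 bar), [RuCl(p-cymene)((R)-BINAP)]Cl (0.5 mol%), EtOH, 60 °C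
Reagents that add atoms: none
Why: Noyori asymmetric hydrogenation of a β-keto ester; the ester-chelated ketone is reduced on one face by the chiral ruthenium hydride, which sets the future C6 centre as S.

Step 2
Reactants: 2 ethyl (3S)-3-(3,4-dimethoxyphenyl)-3-hydroxypropanoate
Product: 3 (3S)-3-(3,4-dimethoxyphenyl)-3-hydroxypropanoic acid
Conditions: LiOH·H2O, THF/H2O, 0 °C → rt; then cold 1 M HCl to pH 3
Reagents that add atoms: lithium hydroxide (its oxygen becomes the acid OH), [Li+].[OH-]
Why: ordinary ester saponification under conditions too mild for dehydration or retro-aldol cleavage, so the carbinol centre is untouched; crystallisation of 3 should allow the enantiomeric purity to be raised if needed.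

Step 3
Reactants: 3 (3S)-3-(3,4-dimethoxyphenyl)-3-hydroxypropanoic acid
Product: 5 (4S)-1-diazo-4-(3,4-dimethoxyphenyl)-4-hydroxybutan-2-one, via mixed carbonic anhydride 4 (not isolated)
Conditions: iBuOCOCl, N-methylmorpholine, THF, −20 °C; then CH2N2, Et2O, −20 → 0 °C
Reagents that add atoms: diazomethane, C=[N+]=[N-]
Why: at −20 °C the chloroformate acylates the carboxylate far faster than the secondary alcohol (as in mixed-anhydride couplings of hydroxy acids), and C-acylation of diazomethane by the anhydride (first half of an Arndt–Eistert sequence) gives the diazoketone while the leaving group falls apart to isobutanol and CO2.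

Step 4
Reactants: 5 (4S)-1-diazo-4-(3,4-dimethoxyphenyl)-4-hydroxybutan-2-one
Product: 6 (5S)-5-(3,4-dimethoxyphenyl)oxolan-3-one
Conditions: Rh2(OAc)4 (1 mol%), CH2Cl2, rt, slow addition of 5
Reagents that add atoms: none
Why: the rhodium carbenoid is trapped by the hydroxyl three carbons away (oxonium ylide, then proton shift: intramolecular O–H insertion), which closes the five-membered ring B ketone faster than attack on the arene and leaves the carbinol centre alone.

Step 5
Reactants: 6 (5S)-5-(3,4-dimethoxyphenyl)oxolan-3-one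
Product: 7 tert-butyl{[(5S)-5-(3,4-dimethoxyphenyl)-2,5-dihydrofuran-3-yl]oxy}dimethylsilane
Conditions: LiN(iPr)2 (LDA), THF, −78 °C; then tBuMe2SiOTf, −78 °C
Reagents that add atoms: tert-butyldimethylsilyl trifluoromethanesulfonate, CC(C)(C)[Si](C)(C)OS(=O)(=O)C(F)(F)F
Why: kinetic enolisation by the hindered amide is expected at the CH2 remote from the ring oxygen (future C5), the side on which 3-oxo-oxolanes generally react, and O-silylation gives the C1=C5 silyl enol ether (kinetic silyl enol ether formation); at −78 °C the enolate does not expel the ring oxygen (reverse of a disfavoured 5-endo-trig closure), so C6 is preserved.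

Step 6
Reactants: 8 homovanillic acid; 9 benzyl bromide
Product: 10 [4-(benzyloxy)-3-methoxyphenyl]acetic acid
Conditions: NaOH (2.5 equiv), EtOH/H2O, reflux; then HCl
Reagents that add atoms: none
Why: Williamson ether synthesis on the phenoxide; in the protic medium the carboxylate is hardly alkylated and any benzyl ester is saponified in the same pot.

Step 7
Reactants: 10 [4-(benzyloxy)-3-methoxyphenyl]acetic acid; 7 tert-butyl{[(5S)-5-(3,4-dimethoxyphenyl)-2,5-dihydrofuran-3-yl]oxy}dimethylsilane
Product: 13 (1S,4S,5R)-7-[4-(benzyloxy)-3-methoxyphenyl]-1-[(tert-butyldimethylsilyl)oxy]-4-(3,4-dimethoxyphenyl)-3-oxabicyclo[3.2.0]heptan-6-one (mixture of epimers at C7 = C2 of the target labels), via acid chloride 11 (not isolated), via arylketene 12 (not isolated)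
Conditions: 10, (COCl)2, cat. DMF, CH2Cl2, rt, evaporate; crude 11 (3 equiv) added slowly to 7 and iPr2NEt in toluene, 80 °C
Reagents that add atoms: none
Why: dehydrochlorination of 11 gives arylketene 12, which adds to the electron-rich alkene 7 in a thermal ketene–alkene [2+2] cycloaddition with the ketene carbonyl carbon bonding to nucleophilic C5 and the aryl-bearing carbon to oxygenated C1; the four-membered ring is necessarily cis-fused, attack on the face of the planar dihydrofuran opposite the neighbouring C6 aryl sets C1 and C5, and C2 forms under kinetic control (aryl expected mainly on the concave face) and is corrected in step 8.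

Step 8
Reactants: 13 the C7-epimeric cycloadduct
Product: 14 (1S,4S,5R,7R)-7-[4-(benzyloxy)-3-methoxyphenyl]-1-[(tert-butyldimethylsilyl)oxy]-4-(3,4-dimethoxyphenyl)-3-oxabicyclo[3.2.0]heptan-6-one
Conditions: DBU (0.3 equiv), CH2Cl2, rt
Reagents that add atoms: none
Why: reversible enolisation at C2 (α to the ketone and benzylic) permits thermodynamic epimerisation, which should place the aryl group on the convex face, cis to the sterically slim C1–O bond and out of the fold of ring B, and so sets C2; C5 cannot invert because the ring fusion must stay cis, and no free hydroxyl is present to start a retro-aldol opening.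

Step 9
Reactants: 14 (1S,4S,5R,7R)-7-[4-(benzyloxy)-3-methoxyphenyl]-1-[(tert-butyldimethylsilyl)oxy]-4-(3,4-dimethoxyphenyl)-3-oxabicyclo[3.2.0]heptan-6-one
Product: 15 (3R,3aS,6S,6aR)-3-[4-(benzyloxy)-3-methoxyphenyl]-3a-[(tert-butyldimethylsilyl)oxy]-6-(3,4-dimethoxyphenyl)tetrahydro-1H,3H-furo[3,4-c]furan-1-one
Conditions: mCPBA (1.5 equiv), NaHCO3 (buffer), CH2Cl2, 0 °C → rt
Reagents that add atoms: meta-chloroperoxybenzoic acid, OOC(=O)c1cccc(Cl)c1
Why: The peracid adds to the strained C4 carbonyl to give a Criegee adduct, from which C2 shifts from C4 to the proximal peroxide oxygen as the carboxylate leaves, so the C2–C4 bond is exchanged for C2–O3 and O3–C4. This is the Baeyer–Villiger ring expansion of a ketene-derived cyclobutanone to a γ-butyrolactone, a well-established reaction class. Ring A is not closed by cyclisation: it arises by one-atom enlargement of the four-membered ring through a 1,2-shift, so no ring-closing trajectory has to be met. No stereocentre is created; C2 migrates with retention and C1, C5 and C6 are spectators, so the cis-fused, exo-aryl arrangement of 14 is carried into 15. The step needs migration of C2 and not of C5, which is secured because C2 is benzylic and carries a para-alkoxyaryl donor, whereas C5 is a plain secondary carbon deactivated by two β-oxygens (on C1 and C6). Bicarbonate buffering and the high rate of cyclobutanone oxidation should keep the silyl ether, the acid-labile benzylic lactone C–O bond and the electron-rich arenes intact.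

Step 10
Reactants: 15 the ring A lactone
Product: 16 (3R,3aS,6S,6aR)-3-[4-(benzyloxy)-3-methoxyphenyl]-3a-[(tert-butyldimethylsilyl)oxy]-6-(3,4-dimethoxyphenyl)tetrahydro-1H,3H-furo[3,4-c]furan-1-ol (both anomers)
Conditions: iBu2AlH (1.1 equiv), CH2Cl2, −78 °C; Rochelle salt work-up
Reagents that add atoms: none
Why: partial reduction of a lactone; the tetrahedral aluminium hemiacetal is stable at −78 °C and collapses only on work-up, so reduction stops at the lactol, whose new C4 centre is of no consequence.

Step 11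
Reactants: 16 the lactol
Product: 17 {[(3R,3aS,6S,6aR)-3-[4-(benzyloxy)-3-methoxyphenyl]-6-(3,4-dimethoxyphenyl)-3,4,6,6a-tetrahydro-1H-furo[3,4-c]furan-3a-yl]oxy}(tert-butyl)dimethylsilane
Conditions: Et3SiH (3 equiv), BF3·OEt2 (1.5 equiv), CH2Cl2, −78 → −40 °C
Reagents that add atoms: none
Why: Lewis-acid ionisation of the lactol to the O3-stabilised oxocarbenium ion at C4 and hydride transfer from the silane (ionic hydrogenation, the usual way from furofuranone lactols to furofurans); at low temperature the benzylic C–O bonds and the tertiary silyl ether should not ionise, and C4 becomes a CH2.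

Step 12
Reactants: 17 the silyl-protected furofuran
Product: 18 (3R,3aS,6S,6aR)-3-[4-(benzyloxy)-3-methoxyphenyl]-6-(3,4-dimethoxyphenyl)-3,4,6,6a-tetrahydro-1H-furo[3,4-c]furan-3a-ol
Conditions: Bu4NF, THF, rt → 50 °C
Reagents that add atoms: none
Why: fluoride-induced Si–O cleavage (desilylation) driven by the strong Si–F bond; the tertiary ether needs mild warming and nothing else in 17 is sensitive to fluoride or base.

Step 13
Reactants: 18 the tertiary alcohol
Product: 19 [(3R,3aS,6S,6aR)-3-[4-(benzyloxy)-3-methoxyphenyl]-6-(3,4-dimethoxyphenyl)-3,4,6,6a-tetrahydro-1H-furo[3,4-c]furan-3a-yl] acetate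
Conditions: Ac2O, Et3N, DMAP, CH2Cl2, rt → 40 °C
Reagents that add atoms: acetic anhydride, CC(=O)OC(C)=O
Why: DMAP-catalysed acylation (nucleophilic catalysis through the N-acetylpyridinium ion) is the standard way to esterify a hindered tertiary alcohol, and with the phenol still masked only the C1 hydroxyl can react.

Step 14
Reactants: 19 the benzyl-protected acetate
Product: 20 [(3R,3aS,6S,6aR)-6-(3,4-dimethoxyphenyl)-3-(4-hydroxy-3-methoxyphenyl)-3,4,6,6a-tetrahydro-1H-furo[3,4-c]furan-3a-yl] acetate (CNP0107105.1)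
Conditions: H2 (1 atm), 10% Pd/C, EtOAc, rt, stopped after one equivalent of H2
Reagents that add atoms: none
Why: palladium-catalysed hydrogenolysis cleaves the aryl benzyl ether much faster than the dialkyl benzylic C–O bonds of rings A and B, and the tertiary acetate is inert.

**Compound list**

1 | ethyl 3-(3,4-dimethoxyphenyl)-3-oxopropanoate | CCOC(=O)CC(=O)c1ccc(OC)c(OC)c1 | starting material
2 | ethyl (3S)-3-(3,4-dimethoxyphenyl)-3-hydroxypropanoate | CCOC(=O)C[C@H](O)c1ccc(OC)c(OC)c1 | intermediate
3 | (3S)-3-(3,4-dimethoxyphenyl)-3-hydroxypropanoic acid | OC(=O)C[C@H](O)c1ccc(OC)c(OC)c1 | intermediate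
4 | mixed isobutyl carbonic anhydride of 3 (not isolated) | CC(C)COC(=O)OC(=O)C[C@H](O)c1ccc(OC)c(OC)c1 | intermediate
5 | (4S)-1-diazo-4-(3,4-dimethoxyphenyl)-4-hydroxybutan-2-one | [N-]=[N+]=CC(=O)C[C@H](O)c1ccc(OC)c(OC)c1 | intermediate
6 | (5S)-5-(3,4-dimethoxyphenyl)oxolan-3-one | O=C1CO[C@H](c2ccc(OC)c(OC)c2)C1 | intermediate
7 | tert-butyl{[(5S)-5-(3,4-dimethoxyphenyl)-2,5-dihydrofuran-3-yl]oxy}dimethylsilane | CC(C)(C)[Si](C)(C)OC1=C[C@@H](c2ccc(OC)c(OC)c2)OC1 | intermediate
8 | homovanillic acid, (4-hydroxy-3-methoxyphenyl)acetic acid | COc1cc(CC(O)=O)ccc1O | starting material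
9 | benzyl bromide | BrCc1ccccc1 | starting material
10 | [4-(benzyloxy)-3-methoxyphenyl]acetic acid | COc1cc(CC(O)=O)ccc1OCc1ccccc1 | intermediate
11 | [4-(benzyloxy)-3-methoxyphenyl]acetyl chloride (not isolated) | COc1cc(CC(Cl)=O)ccc1OCc1ccccc1 | intermediate
12 | 2-[4-(benzyloxy)-3-methoxyphenyl]ethen-1-one, the arylketene (not isolated) | COc1cc(C=C=O)ccc1OCc1ccccc1 | intermediate
13 | (1S,4S,5R)-7-[4-(benzyloxy)-3-methoxyphenyl]-1-[(tert-butyldimethylsilyl)oxy]-4-(3,4-dimethoxyphenyl)-3-oxabicyclo[3.2.0]heptan-6-one, epimer mixture at C7 (C2 of the target labels) | COc1cc(C2C(=O)[C@@H]3[C@@H](c4ccc(OC)c(OC)c4)OC[C@]23O[Si](C)(C)C(C)(C)C)ccc1OCc1ccccc1 | intermediate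
14 | (1S,4S,5R,7R)-7-[4-(benzyloxy)-3-methoxyphenyl]-1-[(tert-butyldimethylsilyl)oxy]-4-(3,4-dimethoxyphenyl)-3-oxabicyclo[3.2.0]heptan-6-one (aryl on the convex face, cis to OSi) | COc1cc([C@H]2C(=O)[C@@H]3[C@@H](c4ccc(OC)c(OC)c4)OC[C@]23O[Si](C)(C)C(C)(C)C)ccc1OCc1ccccc1 | intermediate
15 | (3R,3aS,6S,6aR)-3-[4-(benzyloxy)-3-methoxyphenyl]-3a-[(tert-butyldimethylsilyl)oxy]-6-(3,4-dimethoxyphenyl)tetrahydro-1H,3H-furo[3,4-c]furan-1-one | COc1cc([C@H]2OC(=O)[C@@H]3[C@@H](c4ccc(OC)c(OC)c4)OC[C@]23O[Si](C)(C)C(C)(C)C)ccc1OCc1ccccc1 | intermediate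
16 | (3R,3aS,6S,6aR)-3-[4-(benzyloxy)-3-methoxyphenyl]-3a-[(tert-butyldimethylsilyl)oxy]-6-(3,4-dimethoxyphenyl)tetrahydro-1H,3H-furo[3,4-c]furan-1-ol, both anomers | COc1cc([C@H]2OC(O)[C@@H]3[C@@H](c4ccc(OC)c(OC)c4)OC[C@]23O[Si](C)(C)C(C)(C)C)ccc1OCc1ccccc1 | intermediate
17 | {[(3R,3aS,6S,6aR)-3-[4-(benzyloxy)-3-methoxyphenyl]-6-(3,4-dimethoxyphenyl)-3,4,6,6a-tetrahydro-1H-furo[3,4-c]furan-3a-yl]oxy}(tert-butyl)dimethylsilane | COc1cc([C@H]2OC[C@@H]3[C@@H](c4ccc(OC)c(OC)c4)OC[C@]23O[Si](C)(C)C(C)(C)C)ccc1OCc1ccccc1 | intermediate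
18 | (3R,3aS,6S,6aR)-3-[4-(benzyloxy)-3-methoxyphenyl]-6-(3,4-dimethoxyphenyl)-3,4,6,6a-tetrahydro-1H-furo[3,4-c]furan-3a-ol | COc1cc([C@H]2OC[C@@H]3[C@@H](c4ccc(OC)c(OC)c4)OC[C@]23O)ccc1OCc1ccccc1 | intermediate
19 | [(3R,3aS,6S,6aR)-3-[4-(benzyloxy)-3-methoxyphenyl]-6-(3,4-dimethoxyphenyl)-3,4,6,6a-tetrahydro-1H-furo[3,4-c]furan-3a-yl] acetate | COc1cc([C@H]2OC[C@@H]3[C@@H](c4ccc(OC)c(OC)c4)OC[C@]23OC(C)=O)ccc1OCc1ccccc1 | intermediate
20 | [(3R,3aS,6S,6aR)-6-(3,4-dimethoxyphenyl)-3-(4-hydroxy-3-methoxyphenyl)-3,4,6,6a-tetrahydro-1H-furo[3,4-c]furan-3a-yl] acetate | COc1cc([C@H]2OC[C@@H]3[C@@H](c4ccc(OC)c(OC)c4)OC[C@]23OC(C)=O)ccc1O | target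

**Step count.** 14 steps in total; longest linear sequence 13 steps (steps 1–5 and 7–14).

**Steps most likely to fail**

Step 7. The arylketene may dimerise or oligomerise faster than the trisubstituted silyl enol ether intercepts it, or C-acylation with silyl transfer may overtake ring closure. The fallback sets out from 10 and switches to a halogenated ketene, the class that adds most readily to silyl enol ethers. The dianion of 10 (LDA, 2.2 equiv, THF, −78 °C) is chlorinated with CCl4 to 2-[4-(benzyloxy)-3-methoxyphenyl]-2-chloroacetic acid F1, which (COCl)2 converts into 2-[4-(benzyloxy)-3-methoxyphenyl]-2-chloroacetyl chloride F2. With Et3N in the presence of 7 this gives [4-(benzyloxy)-3-methoxyphenyl](chloro)ketene F3, which is more electrophilic and slower to dimerise. Its cycloadduct, the 7-chloro analogue of the cyclobutanone F4, is dechlorinated with Bu3SnH and AIBN in toluene at 80 °C. This returns the route to 13, which then goes through step 8 as before.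

Step 8. The equilibrium may not lie far enough towards the convex-face aryl epimer, or the base may start β-elimination of the silyloxy group. The fallback sets out from the concave-aryl epimer contained in 13 and corrects C2 after oxygen insertion instead of before it. Oxidation as in step 9 gives the C3-epimeric lactone (3S,3aS,6S,6aR)-furofuranone F5. LiOH followed by careful acidification opens it to the hydroxy acid (2S,3R,4S)-4-{(S)-[4-(benzyloxy)-3-methoxyphenyl](hydroxy)methyl}-4-[(tert-butyldimethylsilyl)oxy]-2-(3,4-dimethoxyphenyl)oxolane-3-carboxylic acid F6. Mitsunobu lactonisation (PPh3, DIAD, THF, 0 °C) then closes the ring with inversion at the benzylic carbinol, which returns the route to 15.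

Step 9. C5 may migrate in place of C2 (regiochemical leakage in the Criegee adduct), or the peracid may attack the electron-rich arenes. The fallback sets out from 14 and inserts the oxygen photochemically. Irradiation through Pyrex (λ > 300 nm) in MeOH cleaves the C2–C4 bond on the benzylic side (Norrish α-cleavage). The acyl–benzyl biradical recloses through the carbonyl oxygen to a cyclic oxacarbene, which inserts into the O–H bond of methanol, so the ketone oxygen itself becomes O3. The product is the methyl acetal (3R,3aS,6S,6aR)-1-methoxy analogue of the lactol F7. Et3SiH with BF3·OEt2 at −78 °C reduces F7 directly, so the route is rejoined at 17 without passing through 15 and 16.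

**Further compounds**

F1 | step 7 | 2-[4-(benzyloxy)-3-methoxyphenyl]-2-chloroacetic acid (racemic) | COc1cc(C(Cl)C(O)=O)ccc1OCc1ccccc1
F2 | step 7 | 2-[4-(benzyloxy)-3-methoxyphenyl]-2-chloroacetyl chloride (racemic) | COc1cc(C(Cl)C(Cl)=O)ccc1OCc1ccccc1
F3 | step 7 | [4-(benzyloxy)-3-methoxyphenyl](chloro)ketene | COc1cc(C(Cl)=C=O)ccc1OCc1ccccc1
F4 | step 7 | 7-chloro analogue of 13, chlorine and aryl both on C7 (C2 of the target labels), mixture at that carbon | COc1cc(C2(Cl)C(=O)[C@@H]3[C@@H](c4ccc(OC)c(OC)c4)OC[C@]23O[Si](C)(C)C(C)(C)C)ccc1OCc1ccccc1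
F5 | step 8 | (3S,3aS,6S,6aR)-3-[4-(benzyloxy)-3-methoxyphenyl]-3a-[(tert-butyldimethylsilyl)oxy]-6-(3,4-dimethoxyphenyl)tetrahydro-1H,3H-furo[3,4-c]furan-1-one (C3 epimer of 15) | COc1cc([C@@H]2OC(=O)[C@@H]3[C@@H](c4ccc(OC)c(OC)c4)OC[C@]23O[Si](C)(C)C(C)(C)C)ccc1OCc1ccccc1
F6 | step 8 | (2S,3R,4S)-4-{(S)-[4-(benzyloxy)-3-methoxyphenyl](hydroxy)methyl}-4-[(tert-butyldimethylsilyl)oxy]-2-(3,4-dimethoxyphenyl)oxolane-3-carboxylic acid | COc1cc([C@H](O)[C@@]2(O[Si](C)(C)C(C)(C)C)CO[C@H](c3ccc(OC)c(OC)c3)[C@H]2C(O)=O)ccc1OCc1ccccc1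
F7 | step 9 | (3R,3aS,6S,6aR)-3-[4-(benzyloxy)-3-methoxyphenyl]-3a-[(tert-butyldimethylsilyl)oxy]-6-(3,4-dimethoxyphenyl)-1-methoxyhexahydrofuro[3,4-c]furan, both anomers | COc1cc([C@H]2OC(OC)[C@@H]3[C@@H](c4ccc(OC)c(OC)c4)OC[C@]23O[Si](C)(C)C(C)(C)C)ccc1OCc1ccccc1
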